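**Assumption:** the SMILES is read literally. Ring A (prenyl ring) is 2S,6R with the C2 and C6 substituents cis; ring B (hydroxyprenyl ring) is 2′R,6′S with them trans; all chain olefins and the side-chain olefin are E.

## Retrosynthetic overview

1. Wittig disconnections at C11=C12 and C11′=C12′ give the commercial C10 dialdehyde 14 and two C20 phosphonium salts: 13 (ring A, cis, prenyl) and 21 (ring B, trans, hydroxyprenyl).
2. Key bond: the only C–O bond of the target, made by (E)-selective allylic C–H hydroxylation of the prenyl group (17 → 18) while the ring olefin is switched off by an allylic ester; up to 5 the two halves share every intermediate.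
3. C6 and C6′: anti-SN2′ transfer of a C6 dienyl unit (one stock solution of Grignard reagent 10) onto an allylic picolinate. The ester C–O bond is formed with inversion (Mitsunobu, ring A) or retention (acylation, ring B) from the single alcohol 5, and this is the cis/trans switch.
4. C2 and C2′: one new Cu-catalysed enantioselective conjugate prenylation of the cross-conjugated dienone 2.
5. Rings: no ring is formed; both cyclohexene rings come from commercial 2,4,4-trimethylcyclohex-2-en-1-one, and ring A and ring B branch at 5.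

## Route

Step 1
Reactants: 1 2,4,4-trimethylcyclohex-2-en-1-one
Product: 2 2,4,4-trimethylcyclohexa-2,5-dien-1-one
Conditions: DDQ (1.3 equiv.), 1,4-dioxane, 100 °C
Reagents that add atoms: none
Why: DDQ dehydrogenation of the enone on its saturated side (hydride abstraction from the dienol) gives the cross-conjugated dienone, the quaternary C4 ruling out aromatisation; no stereocentre is formed.

Step 2
Reactants: 2 2,4,4-trimethylcyclohexa-2,5-dien-1-one; 3 4,4,5,5-tetramethyl-2-(3-methylbut-2-en-1-yl)-1,3,2-dioxaborolane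
Product: 4 (5S)-2,4,4-trimethyl-5-(3-methylbut-2-en-1-yl)cyclohex-2-en-1-one
Conditions: CuCl (5 mol %), the appropriate enantiomer of a diphenylethylenediamine-derived sulfonate-bearing trans-imidazolinium salt (5.5 mol %), NaOt-Bu (20 mol %), MeOH (2 equiv.), THF, −30 °C
Reagents that add atoms: none
Why: Proposed new method: a chiral (N-heterocyclic carbene)Cu–prenyl species formed by B-to-Cu transmetalation should π-complex the less substituted, more electrophilic C5=C6 enone (the α-methylated C2=C3 enone is much slower), add oxidatively to a trivalent-copper β-cuprio enolate and eliminate reductively through the CH2 terminus of the allyl ligand, because C–C bonding through the CMe2 terminus (and likewise the closed six-membered 1,2-carbonyl addition through that terminus) would put two fully substituted carbons side by side next to the ring CMe2 group, while the ligand pocket differentiates the faces at C5 and sets the 5S centre (the ligand enantiomer that gives this sense of induction is used) and methanol protonates the enolate to turn the catalyst over; the closest known reactions are Cu-catalysed asymmetric conjugate additions of dialkylzinc and Grignard reagents to 4,4-disubstituted cyclohexadienones, NHC–Cu-catalysed allyl additions from allyl–B(pin) reagents to carbonyl compounds and dienoates, and stoichiometric allylic cuprate conjugate additions.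

Step 3
Reactants: 4 (5S)-2,4,4-trimethyl-5-(3-methylbut-2-en-1-yl)cyclohex-2-en-1-one
Product: 5 (1R,5S)-2,4,4-trimethyl-5-(3-methylbut-2-en-1-yl)cyclohex-2-en-1-ol
Conditions: NaBH4, CeCl3·7H2O, MeOH, −78 → −20 °C
Reagents that add atoms: none
Why: Luche reduction: the CeCl3-activated carbonyl takes hydride 1,2 and axially on the half-chair that keeps the C5 prenyl group equatorial (the carvone-to-cis-carveol precedent), which sets C1 as R with the hydroxyl cis to the prenyl group and leaves both olefins alone.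

Step 4
Reactants: 6 (2E)-3-methylpent-2-en-4-yn-1-ol
Product: 7 tert-butyl(dimethyl){[(2E)-3-methylpent-2-en-4-yn-1-yl]oxy}silane
Conditions: TBSCl, imidazole, CH2Cl2, 0 → 23 °C
Reagents that add atoms: tert-butyldimethylsilyl chloride, CC(C)(C)[Si](C)(C)Cl
Why: Standard silylation of a primary alcohol; the silyl ether masks the hydroxyl for the organometallic steps and is later removed by the same acid that forms the phosphonium salt.

Step 5
Reactants: 7 tert-butyl(dimethyl){[(2E)-3-methylpent-2-en-4-yn-1-yl]oxy}silane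
Product: 9 tert-butyl{[(2E,4E)-5-iodo-3-methylpenta-2,4-dien-1-yl]oxy}dimethylsilane, via dienylzirconocene chloride 8 (not isolated)
Conditions: Cp2Zr(H)Cl (1.3 equiv.), THF, 23 °C, dark; then I2, 0 °C
Reagents that add atoms: iodine, II
Why: Hydrozirconation adds Zr–H syn across the terminal alkyne with Zr at the terminus and iodinolysis of the C–Zr bond goes with retention, so the new olefin is E and the existing (E)-olefin of 7 is untouched.

Step 6
Reactants: 9 tert-butyl{[(2E,4E)-5-iodo-3-methylpenta-2,4-dien-1-yl]oxy}dimethylsilane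
Product: 10 chloro[(1E,3E)-5-{[tert-butyl(dimethyl)silyl]oxy}-3-methylpenta-1,3-dien-1-yl]magnesium (LiCl complex, obtained as a titrated THF solution that is kept at 0 °C and divided between steps 8 and 13)
Conditions: i-PrMgCl·LiCl (0.95 equiv.), THF, 0 → 23 °C; titration of an aliquot
Reagents that add atoms: isopropylmagnesium chloride lithium chloride complex (i-PrMgCl·LiCl), CC(C)[Mg]Cl.[Li+].[Cl-]
Why: Iodine–magnesium exchange of the conjugated alkenyl iodide with i-PrMgCl·LiCl goes with retention of the (E)-geometry and tolerates the silyl ether, and the slight excess of 9 ensures that no i-PrMgCl is left to attack the picolinate esters in the later couplings.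

Step 7
Reactants: 5 (1R,5S)-2,4,4-trimethyl-5-(3-methylbut-2-en-1-yl)cyclohex-2-en-1-ol
Product: 11 (1S,5S)-2,4,4-trimethyl-5-(3-methylbut-2-en-1-yl)cyclohex-2-en-1-yl pyridine-2-carboxylate
Conditions: picolinic acid, PPh3, DIAD, THF, −20 → 0 °C
Reagents that add atoms: picolinic acid (pyridine-2-carboxylic acid), OC(=O)c1ccccn1
Why: Mitsunobu esterification: SN2 displacement of the oxyphosphonium ion by picolinate inverts C1 to S (ester trans to the prenyl group), SN2′ leakage being blocked by the neopentylic γ-carbon.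

Step 8
Reactants: 11 (1S,5S)-2,4,4-trimethyl-5-(3-methylbut-2-en-1-yl)cyclohex-2-en-1-yl pyridine-2-carboxylate; 10 chloro[(1E,3E)-5-{[tert-butyl(dimethyl)silyl]oxy}-3-methylpenta-1,3-dien-1-yl]magnesium (THF solution)
Product: 12 tert-butyl(dimethyl){[(2E,4E)-3-methyl-5-[(1R,5S)-2,6,6-trimethyl-5-(3-methylbut-2-en-1-yl)cyclohex-2-en-1-yl]penta-2,4-dien-1-yl]oxy}silane
Conditions: 10 (1.6 equiv.), CuBr·SMe2 (30 mol %), THF, −40 → 0 °C; aq. NH4Cl
Reagents that add atoms: none
Why: The Cu-catalysed substitution of an allylic picolinate by a Grignard reagent (the magnesium-chelated pyridyl ester is the leaving group) is anti-SN2′ selective: the dienyl group enters at the γ-carbon on the face opposite the pseudoaxial ester, that is cis to the equatorial prenyl group, which sets the 6R centre of ring A and puts the ring olefin in the ε-position.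

Step 9
Reactants: 12 tert-butyl(dimethyl){[(2E,4E)-3-methyl-5-[(1R,5S)-2,6,6-trimethyl-5-(3-methylbut-2-en-1-yl)cyclohex-2-en-1-yl]penta-2,4-dien-1-yl]oxy}silane
Product: 13 [(2E,4E)-3-methyl-5-[(1R,5S)-2,6,6-trimethyl-5-(3-methylbut-2-en-1-yl)cyclohex-2-en-1-yl]penta-2,4-dien-1-yl](triphenyl)phosphonium bromide
Conditions: PPh3·HBr (1.1 equiv.), MeOH–CH2Cl2, 0 → 23 °C
Reagents that add atoms: triphenylphosphine hydrobromide, Br.P(c1ccccc1)(c1ccccc1)c1ccccc1
Why: Acidic methanolysis of the dienylic silyl ether and SN1 ionisation give the 3-methylpentadienyl cation, which PPh3 captures at the unhindered primary terminus (the vinyl-ionol-to-phosphonium reaction of carotenoid synthesis); the C6 stereocentre is not part of the cation and is kept.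

Step 10
Reactants: 13 [(2E,4E)-3-methyl-5-[(1R,5S)-2,6,6-trimethyl-5-(3-methylbut-2-en-1-yl)cyclohex-2-en-1-yl]penta-2,4-dien-1-yl](triphenyl)phosphonium bromide; 14 (2E,4E,6E)-2,7-dimethylocta-2,4,6-trienedial
Product: 16 (2E,4E,6E,8E,10E,12E)-2,7,11-trimethyl-13-[(1R,5S)-2,6,6-trimethyl-5-(3-methylbut-2-en-1-yl)cyclohex-2-en-1-yl]trideca-2,4,6,8,10,12-hexaenal, via phosphonium ylide 15 (not isolated)
Conditions: 14 (3 equiv.), NaOMe (1.1 equiv., slow addition), CH2Cl2–MeOH, 0 → 23 °C; then I2 (0.5 mol %), hexane, 23 °C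
Reagents that add atoms: none
Why: Wittig olefination of the semi-stabilised ylide with a threefold excess of the symmetric dialdehyde gives the mono-adduct, and iodine-catalysed equilibration turns the new C11=C12 bond E; the unconjugated C6 centre is not acidic enough for methoxide.

Step 11
Reactants: 5 (1R,5S)-2,4,4-trimethyl-5-(3-methylbut-2-en-1-yl)cyclohex-2-en-1-ol
Product: 17 (1R,5S)-2,4,4-trimethyl-5-(3-methylbut-2-en-1-yl)cyclohex-2-en-1-yl pyridine-2-carboxylate
Conditions: picolinic acid, DCC, DMAP (10 mol %), CH2Cl2, 23 °C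
Reagents that add atoms: picolinic acid (pyridine-2-carboxylic acid), OC(=O)c1ccccn1
Why: Steglich esterification acylates the alcohol oxygen, so C1 keeps its R configuration and the ester stays cis to the prenyl group.

Step 12
Reactants: 17 (1R,5S)-2,4,4-trimethyl-5-(3-methylbut-2-en-1-yl)cyclohex-2-en-1-yl pyridine-2-carboxylate
Product: 18 (1R,5S)-5-[(2E)-4-hydroxy-3-methylbut-2-en-1-yl]-2,4,4-trimethylcyclohex-2-en-1-yl pyridine-2-carboxylate
Conditions: SeO2 (20 mol %), t-BuOOH (2.5 equiv., in decane), salicylic acid (10 mol %), CH2Cl2, 0 → 23 °C, stopped near 70 % conversion, 17 recycled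
Reagents that add atoms: tert-butyl hydroperoxide, CC(C)(C)OO (terminal oxidant; its oxygen is relayed by the SeO2 catalyst, O=[Se]=O)
Why: Sharpless allylic hydroxylation (ene reaction of the selenium oxide with the olefin, then [2,3]-sigmatropic shift of the allylseleninic acid) attacks the gem-dimethyl olefin at its (E)-methyl group because that is the only electron-rich olefin left, the ring olefin being deactivated by its allylic ester as the 2,3-olefin of geranyl acetate is, so the C–O bond of the target and the (E)-trisubstituted geometry are made in one step without touching a stereocentre.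

Step 13
Reactants: 18 (1R,5S)-5-[(2E)-4-hydroxy-3-methylbut-2-en-1-yl]-2,4,4-trimethylcyclohex-2-en-1-yl pyridine-2-carboxylate; 10 chloro[(1E,3E)-5-{[tert-butyl(dimethyl)silyl]oxy}-3-methylpenta-1,3-dien-1-yl]magnesium (THF solution)
Product: 20 (2E)-4-[(1R,5S)-5-[(1E,3E)-5-{[tert-butyl(dimethyl)silyl]oxy}-3-methylpenta-1,3-dien-1-yl]-4,6,6-trimethylcyclohex-3-en-1-yl]-2-methylbut-2-en-1-ol, via chloromagnesium alkoxide 19 (not isolated)
Conditions: 18, t-BuMgCl (1.0 equiv.), THF, −40 °C; then CuBr·SMe2 (30 mol %), 10 (2.3 equiv.), −40 → 0 °C; aq. NH4Cl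
Reagents that add atoms: none
Why: After the hydroxyl is parked as its magnesium alkoxide by the hindered, non-nucleophilic base, the same Cu-catalysed anti-SN2′ picolinate substitution delivers the dienyl group to the γ-carbon on the face opposite the ester, which here is trans to the side chain, setting the 6′S centre of ring B and the ε-olefin.

Step 14
Reactants: 20 (2E)-4-[(1R,5S)-5-[(1E,3E)-5-{[tert-butyl(dimethyl)silyl]oxy}-3-methylpenta-1,3-dien-1-yl]-4,6,6-trimethylcyclohex-3-en-1-yl]-2-methylbut-2-en-1-ol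
Product: 21 [(2E,4E)-5-[(1S,5R)-5-[(2E)-4-hydroxy-3-methylbut-2-en-1-yl]-2,6,6-trimethylcyclohex-2-en-1-yl]-3-methylpenta-2,4-dien-1-yl](triphenyl)phosphonium bromide
Conditions: PPh3·HBr (1.05 equiv.), MeOH–CH2Cl2, 0 → 20 °C
Reagents that add atoms: triphenylphosphine hydrobromide, Br.P(c1ccccc1)(c1ccccc1)c1ccccc1
Why: As in step 9, only the dienylic silyl ether gives a stabilised pentadienyl cation under PPh3·HBr in methanol at or below 20 °C, whereas the isolated 2-methylallylic alcohol needs heat to react and stays free.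

Step 15
Reactants: 21 [(2E,4E)-5-[(1S,5R)-5-[(2E)-4-hydroxy-3-methylbut-2-en-1-yl]-2,6,6-trimethylcyclohex-2-en-1-yl]-3-methylpenta-2,4-dien-1-yl](triphenyl)phosphonium bromide; 16 (2E,4E,6E,8E,10E,12E)-2,7,11-trimethyl-13-[(1R,5S)-2,6,6-trimethyl-5-(3-methylbut-2-en-1-yl)cyclohex-2-en-1-yl]trideca-2,4,6,8,10,12-hexaenal
Product: 23 (2S,6R,2′R,6′S)-2′-[(2E)-4-hydroxy-3-methylbut-2-en-1-yl]-2-(3-methylbut-2-en-1-yl)-ε,ε-carotene (CNP0304855.1), via phosphonium ylide 22 (not isolated)
Conditions: NaOMe (2.5 equiv.), CH2Cl2–MeOH, 0 °C; then 16, 0 → 23 °C; then heptane, 95 °C, N2, dark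
Reagents that add atoms: none
Why: Wittig olefination (the hydroxyl is tolerated as its alkoxide) joins the halves at C11′=C12′ and thermal equilibration in heptane gives the all-E polyene, the four ring stereocentres being remote from any acidic or reactive site.

## Compound list

1 | 2,4,4-trimethylcyclohex-2-en-1-one | CC1=CC(C)(C)CCC1=O | starting material
2 | 2,4,4-trimethylcyclohexa-2,5-dien-1-one | CC1=CC(C)(C)C=CC1=O | intermediate
3 | 4,4,5,5-tetramethyl-2-(3-methylbut-2-en-1-yl)-1,3,2-dioxaborolane (prenyl–B(pin)) | CC(C)=CCB1OC(C)(C)C(C)(C)O1 | starting material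
4 | (5S)-2,4,4-trimethyl-5-(3-methylbut-2-en-1-yl)cyclohex-2-en-1-one | CC(C)=CC[C@H]1CC(=O)C(C)=CC1(C)C | intermediate
5 | (1R,5S)-2,4,4-trimethyl-5-(3-methylbut-2-en-1-yl)cyclohex-2-en-1-ol (hydroxyl cis to prenyl) | CC(C)=CC[C@H]1C[C@@H](O)C(C)=CC1(C)C | intermediate
6 | (2E)-3-methylpent-2-en-4-yn-1-ol | C#C/C(C)=C/CO | starting material
7 | tert-butyl(dimethyl){[(2E)-3-methylpent-2-en-4-yn-1-yl]oxy}silane | C#C/C(C)=C/CO[Si](C)(C)C(C)(C)C | intermediate
8 | chlorobis(cyclopentadienyl)[(1E,3E)-5-{[tert-butyl(dimethyl)silyl]oxy}-3-methylpenta-1,3-dien-1-yl]zirconium (cyclopentadienyl rings drawn σ-bound) | Cl[Zr](C1C=CC=C1)(C1C=CC=C1)/C=C/C(C)=C/CO[Si](C)(C)C(C)(C)C | intermediate (not isolated)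
9 | tert-butyl{[(2E,4E)-5-iodo-3-methylpenta-2,4-dien-1-yl]oxy}dimethylsilane | I/C=C/C(C)=C/CO[Si](C)(C)C(C)(C)C | intermediate
10 | chloro[(1E,3E)-5-{[tert-butyl(dimethyl)silyl]oxy}-3-methylpenta-1,3-dien-1-yl]magnesium (LiCl complex, titrated THF solution) | Cl[Mg]/C=C/C(C)=C/CO[Si](C)(C)C(C)(C)C | intermediate
11 | (1S,5S)-2,4,4-trimethyl-5-(3-methylbut-2-en-1-yl)cyclohex-2-en-1-yl pyridine-2-carboxylate (ester trans to prenyl) | CC(C)=CC[C@H]1C[C@H](OC(=O)c2ccccn2)C(C)=CC1(C)C | intermediate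
12 | tert-butyl(dimethyl){[(2E,4E)-3-methyl-5-[(1R,5S)-2,6,6-trimethyl-5-(3-methylbut-2-en-1-yl)cyclohex-2-en-1-yl]penta-2,4-dien-1-yl]oxy}silane | CC(C)=CC[C@H]1CC=C(C)[C@@H](/C=C/C(C)=C/CO[Si](C)(C)C(C)(C)C)C1(C)C | intermediate
13 | [(2E,4E)-3-methyl-5-[(1R,5S)-2,6,6-trimethyl-5-(3-methylbut-2-en-1-yl)cyclohex-2-en-1-yl]penta-2,4-dien-1-yl](triphenyl)phosphonium bromide | CC(C)=CC[C@H]1CC=C(C)[C@@H](/C=C/C(C)=C/C[P+](c2ccccc2)(c2ccccc2)c2ccccc2)C1(C)C.[Br-] | intermediate
14 | (2E,4E,6E)-2,7-dimethylocta-2,4,6-trienedial | O=C/C(C)=C/C=C/C=C(C)/C=O | starting material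
15 | {(2E,4E)-3-methyl-5-[(1R,5S)-2,6,6-trimethyl-5-(3-methylbut-2-en-1-yl)cyclohex-2-en-1-yl]penta-2,4-dien-1-ylidene}(triphenyl)phosphorane | CC(C)=CC[C@H]1CC=C(C)[C@@H](/C=C/C(C)=C/C=P(c2ccccc2)(c2ccccc2)c2ccccc2)C1(C)C | intermediate (not isolated)
16 | (2E,4E,6E,8E,10E,12E)-2,7,11-trimethyl-13-[(1R,5S)-2,6,6-trimethyl-5-(3-methylbut-2-en-1-yl)cyclohex-2-en-1-yl]trideca-2,4,6,8,10,12-hexaenal | CC(C)=CC[C@H]1CC=C(C)[C@@H](/C=C/C(C)=C/C=C/C(C)=C/C=C/C=C(C)/C=O)C1(C)C | intermediate
17 | (1R,5S)-2,4,4-trimethyl-5-(3-methylbut-2-en-1-yl)cyclohex-2-en-1-yl pyridine-2-carboxylate (ester cis to prenyl) | CC(C)=CC[C@H]1C[C@@H](OC(=O)c2ccccn2)C(C)=CC1(C)C | intermediate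
18 | (1R,5S)-5-[(2E)-4-hydroxy-3-methylbut-2-en-1-yl]-2,4,4-trimethylcyclohex-2-en-1-yl pyridine-2-carboxylate | OC/C(C)=C/C[C@H]1C[C@@H](OC(=O)c2ccccn2)C(C)=CC1(C)C | intermediate
19 | chloromagnesium alkoxide of 18 (primary alkoxide) | Cl[Mg]OC/C(C)=C/C[C@H]1C[C@@H](OC(=O)c2ccccn2)C(C)=CC1(C)C | intermediate (not isolated)
20 | (2E)-4-[(1R,5S)-5-[(1E,3E)-5-{[tert-butyl(dimethyl)silyl]oxy}-3-methylpenta-1,3-dien-1-yl]-4,6,6-trimethylcyclohex-3-en-1-yl]-2-methylbut-2-en-1-ol | OC/C(C)=C/C[C@H]1CC=C(C)[C@H](/C=C/C(C)=C/CO[Si](C)(C)C(C)(C)C)C1(C)C | intermediate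
21 | [(2E,4E)-5-[(1S,5R)-5-[(2E)-4-hydroxy-3-methylbut-2-en-1-yl]-2,6,6-trimethylcyclohex-2-en-1-yl]-3-methylpenta-2,4-dien-1-yl](triphenyl)phosphonium bromide | OC/C(C)=C/C[C@H]1CC=C(C)[C@H](/C=C/C(C)=C/C[P+](c2ccccc2)(c2ccccc2)c2ccccc2)C1(C)C.[Br-] | intermediate
22 | {(2E,4E)-5-[(1S,5R)-5-[(2E)-4-hydroxy-3-methylbut-2-en-1-yl]-2,6,6-trimethylcyclohex-2-en-1-yl]-3-methylpenta-2,4-dien-1-ylidene}(triphenyl)phosphorane | OC/C(C)=C/C[C@H]1CC=C(C)[C@H](/C=C/C(C)=C/C=P(c2ccccc2)(c2ccccc2)c2ccccc2)C1(C)C | intermediate (not isolated)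
23 | (2E)-2-methyl-4-[(1R,5S)-4,6,6-trimethyl-5-{(1E,3E,5E,7E,9E,11E,13E,15E,17E)-3,7,12,16-tetramethyl-18-[(1R,5S)-2,6,6-trimethyl-5-(3-methylbut-2-en-1-yl)cyclohex-2-en-1-yl]octadeca-1,3,5,7,9,11,13,15,17-nonaen-1-yl}cyclohex-3-en-1-yl]but-2-en-1-ol = (2S,6R,2′R,6′S)-2′-[(2E)-4-hydroxy-3-methylbut-2-en-1-yl]-2-(3-methylbut-2-en-1-yl)-ε,ε-carotene | CC(C)=CC[C@H]1CC=C(C)[C@@H](/C=C/C(C)=C/C=C/C(C)=C/C=C/C=C(C)/C=C/C=C(C)/C=C/[C@H]2C(C)=CC[C@H](C/C=C(\C)CO)C2(C)C)C1(C)C | target

## Step count and risks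

Total steps: 15. Longest linear sequence: 8 steps (1 → 2 → 4 → 5 → 17 → 18 → 20 → 21 → 23; the ring A branch 1 → 2 → 4 → 5 → 11 → 12 → 13 → 16 → 23 is also 8).

The three steps most likely to fail:

First, the new conjugate prenylation (step 2). The risks are 1,2-addition to the carbonyl, transfer through the CMe2 terminus, and low enantioselectivity. The fallback uses known chemistry, sets out from dienone 2 and comes back at enone 4. Dienone 2 undergoes the established Cu-catalysed asymmetric conjugate addition of a dialkylzinc to a 4,4-disubstituted cyclohexadienone. Conditions are Cu(OTf)2 (2 mol %), a binaphthol-derived bis(1-phenylethyl)amine phosphoramidite (4 mol %) and the homoallylic reagent bis(3-methylbut-3-en-1-yl)zinc in toluene at −25 °C. This gives (5S)-2,4,4-trimethyl-5-(3-methylbut-3-en-1-yl)cyclohex-2-en-1-one F1. Its 1,1-disubstituted olefin is then moved one position into the trisubstituted prenyl olefin with RhCl3·3H2O (3 mol %) in ethanol at 70 °C, which gives 4. This costs one extra step and avoids any allyl-metal nucleophile.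

Second, the anti-SN2′ substitution for ring A (step 8). The γ-carbon is neopentylic, so direct SN2 attack at the secondary α-carbon may compete. The fallback sets out from alcohol 5, skips the Mitsunobu step, and comes back at 12. It replaces the intermolecular anti displacement by an intramolecular, directed syn delivery. Alcohol 5 and phenyl isocyanate (Et3N, CH2Cl2) give (1R,5S)-2,4,4-trimethyl-5-(3-methylbut-2-en-1-yl)cyclohex-2-en-1-yl N-phenylcarbamate F2. MeLi at −78 °C converts it into lithium (1R,5S)-2,4,4-trimethyl-5-(3-methylbut-2-en-1-yl)cyclohex-2-en-1-yl N-phenylcarbamate F3. With CuI and Grignard reagent 10, this salt forms a nitrogen-bound copper reagent that transfers the dienyl group to the γ-carbon on the same face as the departing oxygen (Gallina–Goering syn-SN2′). Because the carbamate is cis to the prenyl group, the product is again the cis compound 12.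

Third, the anti-SN2′ substitution for ring B (step 13). The cis ester can only become pseudoaxial together with the side chain, and a free alkoxide is present. The fallback sets out from enone 4 and comes back at phosphonium salt 21. It replaces allylic substitution by conjugate addition and enol triflate reduction. Enone 4, whose ring olefin is electron-poor, is hydroxylated under the conditions of step 12 to (5S)-5-[(2E)-4-hydroxy-3-methylbut-2-en-1-yl]-2,4,4-trimethylcyclohex-2-en-1-one F4. TBSCl and imidazole then give (5S)-5-[(2E)-4-{[tert-butyl(dimethyl)silyl]oxy}-3-methylbut-2-en-1-yl]-2,4,4-trimethylcyclohex-2-en-1-one F5. Cu-catalysed 1,4-addition of Grignard reagent 10 (CuBr·SMe2, THF, −78 → −30 °C) occurs anti to the C5 substituent, as cuprates add to carvone, and gives chloromagnesium (3R,5S)-5-[(2E)-4-{[tert-butyl(dimethyl)silyl]oxy}-3-methylbut-2-en-1-yl]-3-[(1E,3E)-5-{[tert-butyl(dimethyl)silyl]oxy}-3-methylpenta-1,3-dien-1-yl]-2,4,4-trimethylcyclohex-1-en-1-olate F6. This enolate is trapped in the same flask with PhNTf2 as (3R,5S)-5-[(2E)-4-{[tert-butyl(dimethyl)silyl]oxy}-3-methylbut-2-en-1-yl]-3-[(1E,3E)-5-{[tert-butyl(dimethyl)silyl]oxy}-3-methylpenta-1,3-dien-1-yl]-2,4,4-trimethylcyclohex-1-en-1-yl trifluoromethanesulfonate F7. Pd(OAc)2/PPh3, Bu3N and HCO2H in DMF at 60 °C reduce the triflate and leave the ε-olefin in place, giving tert-butyl{[(2E)-4-[(1R,5S)-5-[(1E,3E)-5-{[tert-butyl(dimethyl)silyl]oxy}-3-methylpenta-1,3-dien-1-yl]-4,6,6-trimethylcyclohex-3-en-1-yl]-2-methylbut-2-en-1-yl]oxy}dimethylsilane F8. Finally PPh3·HBr in methanol (conditions of step 14) removes both silyl groups and converts only the dienylic position into the phosphonium salt 21.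

Further compounds
F1 | step 2 | (5S)-2,4,4-trimethyl-5-(3-methylbut-3-en-1-yl)cyclohex-2-en-1-one | CC(=C)CC[C@H]1CC(=O)C(C)=CC1(C)C
F2 | step 8 | (1R,5S)-2,4,4-trimethyl-5-(3-methylbut-2-en-1-yl)cyclohex-2-en-1-yl N-phenylcarbamate | CC(C)=CC[C@H]1C[C@@H](OC(=O)Nc2ccccc2)C(C)=CC1(C)C
F3 | step 8 | lithium (1R,5S)-2,4,4-trimethyl-5-(3-methylbut-2-en-1-yl)cyclohex-2-en-1-yl N-phenylcarbamate (N-lithiated F2) | CC(C)=CC[C@H]1C[C@@H](OC(=O)N([Li])c2ccccc2)C(C)=CC1(C)C
F4 | step 13 | (5S)-5-[(2E)-4-hydroxy-3-methylbut-2-en-1-yl]-2,4,4-trimethylcyclohex-2-en-1-one | OC/C(C)=C/C[C@H]1CC(=O)C(C)=CC1(C)C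
F5 | step 13 | (5S)-5-[(2E)-4-{[tert-butyl(dimethyl)silyl]oxy}-3-methylbut-2-en-1-yl]-2,4,4-trimethylcyclohex-2-en-1-one | CC(C)(C)[Si](C)(C)OC/C(C)=C/C[C@H]1CC(=O)C(C)=CC1(C)C
F6 | step 13 | chloromagnesium (3R,5S)-5-[(2E)-4-{[tert-butyl(dimethyl)silyl]oxy}-3-methylbut-2-en-1-yl]-3-[(1E,3E)-5-{[tert-butyl(dimethyl)silyl]oxy}-3-methylpenta-1,3-dien-1-yl]-2,4,4-trimethylcyclohex-1-en-1-olate | CC(C)(C)[Si](C)(C)OC/C(C)=C/C[C@H]1CC(O[Mg]Cl)=C(C)[C@H](/C=C/C(C)=C/CO[Si](C)(C)C(C)(C)C)C1(C)C
F7 | step 13 | (3R,5S)-5-[(2E)-4-{[tert-butyl(dimethyl)silyl]oxy}-3-methylbut-2-en-1-yl]-3-[(1E,3E)-5-{[tert-butyl(dimethyl)silyl]oxy}-3-methylpenta-1,3-dien-1-yl]-2,4,4-trimethylcyclohex-1-en-1-yl trifluoromethanesulfonate | CC(C)(C)[Si](C)(C)OC/C(C)=C/C[C@H]1CC(OS(=O)(=O)C(F)(F)F)=C(C)[C@H](/C=C/C(C)=C/CO[Si](C)(C)C(C)(C)C)C1(C)C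
F8 | step 13 | tert-butyl{[(2E)-4-[(1R,5S)-5-[(1E,3E)-5-{[tert-butyl(dimethyl)silyl]oxy}-3-methylpenta-1,3-dien-1-yl]-4,6,6-trimethylcyclohex-3-en-1-yl]-2-methylbut-2-en-1-yl]oxy}dimethylsilane | CC(C)(C)[Si](C)(C)OC/C(C)=C/C[C@H]1CC=C(C)[C@H](/C=C/C(C)=C/CO[Si](C)(C)C(C)(C)C)C1(C)C
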